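**Retrosynthetic overview**
- Target ⇐ hydroxy acid 21 (O-acetylation) ⇐ imide 19 (hydroperoxide removal of the Evans auxiliary).
- C5–C6 (sp3–sp2) bond ⇐ B-alkyl Suzuki–Miyaura coupling of the 9-BBN adduct of allyl imide 6 with (E)-2-bromoallylic alcohol 17; retention at the vinyl carbon gives the 6Z alkene.
- C2 stereocentre ⇐ Evans allylation of the (R)-4-benzyloxazolidinone imide of 6-methylhept-5-enoic acid.
- 17 ⇐ (E)-selective bromo-Horner–Wadsworth–Emmons olefination of 3-(furan-3-yl)propanal, then i-Bu2AlH; the aldehyde ⇐ 3-furyllithium + oxetane.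
- No ring is formed in the route; the furan is bought as 3-bromofuran and carried through.

Assumption: 6-methylhept-5-enoic acid (1) is taken to be a catalogue compound.

**Step 1**
Reactants: 1 6-methylhept-5-enoic acid; 2 (4R)-4-benzyl-1,3-oxazolidin-2-one
Product: 4 (4R)-4-benzyl-3-(6-methylhept-5-enoyl)-1,3-oxazolidin-2-one, via mixed pivalic anhydride 3 (not isolated)
Conditions: PivCl, Et3N, THF, −20 °C; then LiCl, 2, −20 °C → rt
Reagents that add atoms: none
Why: Mixed-anhydride N-acylation, in which the LiCl/Et3N-activated oxazolidinone attacks the unhindered acyl carbonyl of the pivalic anhydride; no stereocentre is made.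

**Step 2**
Reactants: 4 (4R)-4-benzyl-3-(6-methylhept-5-enoyl)-1,3-oxazolidin-2-one
Product: 6 (4R)-4-benzyl-3-[(2S)-6-methyl-2-(prop-2-en-1-yl)hept-5-enoyl]-1,3-oxazolidin-2-one, via sodium Z-enolate 5 (not isolated)
Conditions: NaN(SiMe3)2, THF, −78 °C; allyl iodide, −78 → −45 °C
Reagents that add atoms: allyl iodide, C=CCI
Why: Evans asymmetric alkylation, in which the chelated sodium Z-enolate is allylated on the face away from the C4 benzyl group; with the (R)-auxiliary this gives the 2S centre, which becomes 2R by CIP once the allyl arm is extended.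

**Step 3**
Reactants: 7 methyl 2-[bis(2,2,2-trifluoroethoxy)phosphoryl]acetate
Product: 8 methyl 2-[bis(2,2,2-trifluoroethoxy)phosphoryl]-2,2-dibromoacetate
Conditions: Br2, aq NaOH (NaOBr made in the flask), 0 °C, 10 min
Reagents that add atoms: bromine, BrBr
Why: Electrophilic α-halogenation of the doubly activated methylene by hypobromite runs cleanly to the gem-dibromide and so avoids mono/di mixtures.

**Step 4**
Reactants: 8 methyl 2-[bis(2,2,2-trifluoroethoxy)phosphoryl]-2,2-dibromoacetate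
Product: 9 methyl 2-[bis(2,2,2-trifluoroethoxy)phosphoryl]-2-bromoacetate (racemic)
Conditions: SnCl2·2H2O, EtOH/H2O, 0 °C
Reagents that add atoms: none
Why: Reductive monodebromination, in which divalent tin takes one bromine from the gem-dibromide and the stabilised carbanion is protonated, stopping at the monobromide.

**Step 5**
Reactants: 10 3-bromofuran; 11 oxetane
Product: 13 3-(furan-3-yl)propan-1-ol, via furan-3-yllithium 12 (not isolated)
Conditions: n-BuLi, THF, −78 °C; then 11, BF3·OEt2, −78 °C; H2O quench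
Reagents that add atoms: none
Why: Bromine–lithium exchange followed by BF3-promoted SN2 ring opening of oxetane by the aryllithium, kept at −78 °C so that 3-lithiofuran does not isomerise to the 2-isomer.

**Step 6**
Reactants: 13 3-(furan-3-yl)propan-1-ol
Product: 14 3-(furan-3-yl)propanal
Conditions: TEMPO (10 mol%), PhI(OAc)2, CH2Cl2, rt
Reagents that add atoms: none
Why: Oxoammonium-mediated (TEMPO/PhI(OAc)2) alcohol oxidation stops at the aldehyde and leaves the furan untouched.

**Step 7**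
Reactants: 14 3-(furan-3-yl)propanal; 9 methyl 2-[bis(2,2,2-trifluoroethoxy)phosphoryl]-2-bromoacetate
Product: 16 methyl (2E)-2-bromo-5-(furan-3-yl)pent-2-enoate, via potassium phosphonate carbanion 15 (not isolated)
Conditions: KOt-Bu, 18-crown-6, THF, −78 °C; then 14, −78 °C
Reagents that add atoms: none
Why: Horner–Wadsworth–Emmons olefination of Still–Gennari type, in which the electron-poor bis(trifluoroethyl) phosphonate under dissociating conditions eliminates kinetically with the ester cis to the alkyl chain, giving the (E)-α-bromoacrylate that fixes the later alkene geometry.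

**Step 8**
Reactants: 16 methyl (2E)-2-bromo-5-(furan-3-yl)pent-2-enoate
Product: 17 (2E)-2-bromo-5-(furan-3-yl)pent-2-en-1-ol
Conditions: i-Bu2AlH (2.5 equiv), CH2Cl2, −78 → 0 °C; aq potassium sodium tartrate work-up
Reagents that add atoms: none
Why: 1,2-Reduction of the ester by i-Bu2AlH gives the allylic alcohol without touching the vinyl bromide or the alkene geometry.

**Step 9**
Reactants: 6 (4R)-4-benzyl-3-[(2S)-6-methyl-2-(prop-2-en-1-yl)hept-5-enoyl]-1,3-oxazolidin-2-one; 17 (2E)-2-bromo-5-(furan-3-yl)pent-2-en-1-ol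
Product: 19 (4R)-4-benzyl-3-[(2R,6Z)-9-(furan-3-yl)-6-(hydroxymethyl)-2-(4-methylpent-3-en-1-yl)non-6-enoyl]-1,3-oxazolidin-2-one, via B-alkyl-9-BBN borane 18 (not isolated)
Conditions: 9-BBN-H (9-borabicyclo[3.3.1]nonane), THF, 0 °C → rt; then 17, PdCl2(dppf) (5 mol%), AsPh3, aq Cs2CO3, DMF, rt → 40 °C
Reagents that add atoms: none
Why: Anti-Markovnikov hydroboration of the monosubstituted alkene only, then B-alkyl Suzuki–Miyaura coupling in which zerovalent palladium inserts into the C–Br bond and couples with retention, so the new chain is trans to the furylethyl group (6Z) and C2 is untouched.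

**Step 10**
Reactants: 19 (4R)-4-benzyl-3-[(2R,6Z)-9-(furan-3-yl)-6-(hydroxymethyl)-2-(4-methylpent-3-en-1-yl)non-6-enoyl]-1,3-oxazolidin-2-one
Product: 21 (2R,6Z)-9-(furan-3-yl)-6-(hydroxymethyl)-2-(4-methylpent-3-en-1-yl)non-6-enoic acid, via lithium peroxycarboxylate 20 (not isolated)
Conditions: LiOH, 30% H2O2, THF/H2O (3:1), 0 °C; then aq Na2SO3; then 1 M HCl to pH 3
Reagents that add atoms: hydrogen peroxide, OO
Why: Evans auxiliary cleavage, in which hydroperoxide attacks the exocyclic imide carbonyl selectively even at the α-branched acyl group and without epimerising C2; sulfite then reduces the peroxy acid.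

**Step 11**
Reactants: 21 (2R,6Z)-9-(furan-3-yl)-6-(hydroxymethyl)-2-(4-methylpent-3-en-1-yl)non-6-enoic acid
Product: 23 (2R,6Z)-6-[(acetyloxy)methyl]-9-(furan-3-yl)-2-(4-methylpent-3-en-1-yl)non-6-enoic acid (CNP0147819.2), via mixed acetic anhydride 22 (not isolated)
Conditions: Ac2O, pyridine, CH2Cl2, 0 °C → rt; then H2O/THF, rt
Reagents that add atoms: acetic anhydride, CC(=O)OC(C)=O
Why: O-Acylation of the primary allylic alcohol; the mixed anhydride formed at the carboxyl group is hydrolysed back to the acid on aqueous work-up, so only the acetate ester remains.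

**Compound list**
1 | 6-methylhept-5-enoic acid | CC(C)=CCCCC(=O)O | starting material
2 | (4R)-4-benzyl-1,3-oxazolidin-2-one | O=C1N[C@H](Cc2ccccc2)CO1 | starting material
3 | 2,2-dimethylpropanoic 6-methylhept-5-enoic anhydride | CC(C)=CCCCC(=O)OC(=O)C(C)(C)C | intermediate
4 | (4R)-4-benzyl-3-(6-methylhept-5-enoyl)-1,3-oxazolidin-2-one | CC(C)=CCCCC(=O)N1[C@H](Cc2ccccc2)COC1=O | intermediate
5 | sodium (1Z)-1-[(4R)-4-benzyl-2-oxo-1,3-oxazolidin-3-yl]-6-methylhepta-1,5-dien-1-olate | CC(C)=CCC/C=C(\[O-])N1[C@H](Cc2ccccc2)COC1=O.[Na+] | intermediate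
6 | (4R)-4-benzyl-3-[(2S)-6-methyl-2-(prop-2-en-1-yl)hept-5-enoyl]-1,3-oxazolidin-2-one | C=CC[C@H](CCC=C(C)C)C(=O)N1[C@H](Cc2ccccc2)COC1=O | intermediate
7 | methyl 2-[bis(2,2,2-trifluoroethoxy)phosphoryl]acetate | COC(=O)CP(=O)(OCC(F)(F)F)OCC(F)(F)F | starting material
8 | methyl 2-[bis(2,2,2-trifluoroethoxy)phosphoryl]-2,2-dibromoacetate | COC(=O)C(Br)(Br)P(=O)(OCC(F)(F)F)OCC(F)(F)F | intermediate
9 | methyl 2-[bis(2,2,2-trifluoroethoxy)phosphoryl]-2-bromoacetate (racemic) | COC(=O)C(Br)P(=O)(OCC(F)(F)F)OCC(F)(F)F | intermediate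
10 | 3-bromofuran | Brc1ccoc1 | starting material
11 | oxetane | C1COC1 | starting material
12 | furan-3-yllithium | [Li]c1ccoc1 | intermediate
13 | 3-(furan-3-yl)propan-1-ol | OCCCc1ccoc1 | intermediate
14 | 3-(furan-3-yl)propanal | O=CCCc1ccoc1 | intermediate
15 | potassium bromo[bis(2,2,2-trifluoroethoxy)phosphoryl](methoxycarbonyl)methanide | COC(=O)[C-](Br)P(=O)(OCC(F)(F)F)OCC(F)(F)F.[K+] | intermediate
16 | methyl (2E)-2-bromo-5-(furan-3-yl)pent-2-enoate | COC(=O)/C(Br)=C\CCc1ccoc1 | intermediate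
17 | (2E)-2-bromo-5-(furan-3-yl)pent-2-en-1-ol | OC/C(Br)=C\CCc1ccoc1 | intermediate
18 | (4R)-4-benzyl-3-[(2R)-2-[3-(9-borabicyclo[3.3.1]nonan-9-yl)propyl]-6-methylhept-5-enoyl]-1,3-oxazolidin-2-one | B1(CCC[C@H](CCC=C(C)C)C(=O)N2[C@H](Cc3ccccc3)COC2=O)C2CCCC1CCC2 | intermediate
19 | (4R)-4-benzyl-3-[(2R,6Z)-9-(furan-3-yl)-6-(hydroxymethyl)-2-(4-methylpent-3-en-1-yl)non-6-enoyl]-1,3-oxazolidin-2-one | OC/C(=C\CCc1ccoc1)CCC[C@H](CCC=C(C)C)C(=O)N1[C@H](Cc2ccccc2)COC1=O | intermediate
20 | lithium (2R,6Z)-9-(furan-3-yl)-6-(hydroxymethyl)-2-(4-methylpent-3-en-1-yl)non-6-eneperoxoate | OC/C(=C\CCc1ccoc1)CCC[C@H](CCC=C(C)C)C(=O)O[O-].[Li+] | intermediate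
21 | (2R,6Z)-9-(furan-3-yl)-6-(hydroxymethyl)-2-(4-methylpent-3-en-1-yl)non-6-enoic acid | OC/C(=C\CCc1ccoc1)CCC[C@H](CCC=C(C)C)C(=O)O | intermediate
22 | acetic (2R,6Z)-6-[(acetyloxy)methyl]-9-(furan-3-yl)-2-(4-methylpent-3-en-1-yl)non-6-enoic anhydride | CC(=O)OC/C(=C\CCc1ccoc1)CCC[C@H](CCC=C(C)C)C(=O)OC(C)=O | intermediate
23 | (2R,6Z)-6-[(acetyloxy)methyl]-9-(furan-3-yl)-2-(4-methylpent-3-en-1-yl)non-6-enoic acid | CC(=O)OC/C(=C\CCc1ccoc1)CCC[C@H](CCC=C(C)C)C(=O)O | target

**Step count**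
Total: 11 steps. Longest linear sequence: 7 steps (10 → 13 → 14 → 16 → 17 → 19 → 21 → 23). Side branches are two steps each (1 → 6 and 7 → 9).

**Three steps most likely to fail**

Step 5: 3-lithiofuran is thermally fragile and the BF3/oxetane opening can give a poor yield. The fallback sets out from 10 and comes back at 14. 3,3-Diethoxyprop-1-ene is hydroborated with 9-BBN-H (THF, rt) to 9-(3,3-diethoxypropyl)-9-borabicyclo[3.3.1]nonane F1. This is cross-coupled in the same flask with 10 (PdCl2(dppf), aq K3PO4, DMF, 50 °C; B-alkyl Suzuki–Miyaura coupling) to give 3-(3,3-diethoxypropyl)furan F2. Mild acetal hydrolysis (AcOH/THF/H2O, rt) then delivers 14, so neither an organolithium nor the oxidation of step 6 is needed.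

Step 7: the E/Z ratio with an enolisable aliphatic aldehyde may be too low, and reagent 9 may be troublesome to make. The fallback sets out from 14 and comes back at 19. CBr4/PPh3 (CH2Cl2, 0 °C) converts 14 into 3-(4,4-dibromobut-3-en-1-yl)furan F3 (Corey–Fuchs). n-BuLi (2.1 equiv, THF, −78 °C) gives [4-(furan-3-yl)but-1-yn-1-yl]lithium F4, which is trapped with paraformaldehyde as 5-(furan-3-yl)pent-2-yn-1-ol F5. Syn-hydrostannation (Bu3SnH, PdCl2(PPh3)2 cat., THF, 0 °C) puts tin on the carbon next to the carbinol and gives (2E)-5-(furan-3-yl)-2-(tributylstannyl)pent-2-en-1-ol F6 after separation from its regioisomer. I2 (CH2Cl2, 0 °C) replaces tin with retention to give (2E)-5-(furan-3-yl)-2-iodopent-2-en-1-ol F7. F7 takes the place of 17 in the coupling with borane 18 and gives 19; steps 3, 4, 7 and 8 are then not used.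

Step 9: the imide may be attacked by the aqueous base, and the coupling of a vinyl bromide with a hindered fragment may be slow. The fallback sets out from 6 and comes back at 21. The auxiliary is taken off first: LiOH/H2O2 (THF/H2O, 0 °C) gives lithium (2S)-6-methyl-2-(prop-2-en-1-yl)hept-5-eneperoxoate F8, and Na2SO3 reduction and acidification give (2S)-6-methyl-2-(prop-2-en-1-yl)hept-5-enoic acid F9. 9-BBN-H (2.2 equiv; the first equivalent masks the acid as its acyloxyborane with loss of H2) gives 9-borabicyclo[3.3.1]nonan-9-yl (2R)-2-[3-(9-borabicyclo[3.3.1]nonan-9-yl)propyl]-6-methylhept-5-enoate F10. F10 is coupled with 17 (PdCl2(dppf), AsPh3, aq Cs2CO3, DMF) to give hydroxy acid 21 directly. No imide meets the basic coupling medium, and step 10 is skipped.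

**Further compounds**
F1 | step 5 | 9-(3,3-diethoxypropyl)-9-borabicyclo[3.3.1]nonane | CCOC(CCB1C2CCCC1CCC2)OCC
F2 | step 5 | 3-(3,3-diethoxypropyl)furan | CCOC(CCc1ccoc1)OCC
F3 | step 7 | 3-(4,4-dibromobut-3-en-1-yl)furan | BrC(Br)=CCCc1ccoc1
F4 | step 7 | [4-(furan-3-yl)but-1-yn-1-yl]lithium | [Li]C#CCCc1ccoc1
F5 | step 7 | 5-(furan-3-yl)pent-2-yn-1-ol | OCC#CCCc1ccoc1
F6 | step 7 | (2E)-5-(furan-3-yl)-2-(tributylstannyl)pent-2-en-1-ol | OC/C(=C\CCc1ccoc1)[Sn](CCCC)(CCCC)CCCC
F7 | step 7 | (2E)-5-(furan-3-yl)-2-iodopent-2-en-1-ol | OC/C(I)=C\CCc1ccoc1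
F8 | step 9 | lithium (2S)-6-methyl-2-(prop-2-en-1-yl)hept-5-eneperoxoate | C=CC[C@H](CCC=C(C)C)C(=O)O[O-].[Li+]
F9 | step 9 | (2S)-6-methyl-2-(prop-2-en-1-yl)hept-5-enoic acid | C=CC[C@H](CCC=C(C)C)C(=O)O
F10 | step 9 | 9-borabicyclo[3.3.1]nonan-9-yl (2R)-2-[3-(9-borabicyclo[3.3.1]nonan-9-yl)propyl]-6-methylhept-5-enoate | B1(CCC[C@H](CCC=C(C)C)C(=O)OB2C3CCCC2CCC3)C2CCCC1CCC2
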